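## Retrosynthetic overview

1. Target 21 ⇒ 7‑O‑(1,1‑dimethylallyl) ether 19 by an aromatic Claisen shift that forms the C6–prenyl bond; 19 ⇒ isocaviunin 17 ⇒ its 5,7‑dibenzyl ether 16.
2. 16 ⇒ acid 14: the pyranone ring C is the only ring made (rings A and B are bought), closed by forming C4–C4a in an intramolecular Friedel–Crafts acylation.
3. The strategy rests on C4a of ring A: it is ortho to O1, ortho to O5 and para to O7 (a phloroglucinol‑type carbon), and the other carbon ortho to the O1‑bearing C8a is C8, which carries the methoxy group.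
4. 14 ⇒ phenol 8 + enol tosylate 12: the O1–C2 bond is made by addition–elimination; 12 comes from 2,4,5‑trimethoxyphenylacetic acid 9 and methyl formate.
5. 8 ⇒ 2,4,6‑trihydroxybenzaldehyde 1 by dibenzylation, MOM protection, Dakin‑type oxidation, O‑methylation and MOM removal.

Key step: step 11

Remark 1: the target has no stereocentre and is achiral, so the request for a single enantiomer places no demand on the route.
Remark 2: compounds 11–15 are drawn with the Z geometry (oxygen substituent cis to the carboxyl group), which is the one that closes; any E isomer formed is carried along, because the geometry is lost at the acylium stage of step 11.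

## Route

Step 1
Reactants: 1 2,4,6‑trihydroxybenzaldehyde
Product: 3 2,4‑bis(benzyloxy)‑6‑hydroxybenzaldehyde, via 4-(benzyloxy)-2,6-dihydroxybenzaldehyde 2 (not isolated)
Conditions: BnBr (2.05 equiv), K2CO3, DMF, 0 °C → rt
Reagents that add atoms: benzyl bromide, BrCc1ccccc1
Why: Williamson etherification in which the unchelated, most acidic 4‑OH reacts first and one ortho OH second, while the last ortho OH stays hydrogen‑bonded to the formyl oxygen and should not be alkylated with two equivalents.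

Step 2
Reactants: 3 2,4‑bis(benzyloxy)‑6‑hydroxybenzaldehyde
Product: 4 2,4‑bis(benzyloxy)‑6‑(methoxymethoxy)benzaldehyde
Conditions: NaH, MOMCl, DMF, 0 °C → rt
Reagents that add atoms: chloromethyl methyl ether, COCCl
Why: Williamson‑type acetal protection after full deprotonation of the chelated phenol (the aldehyde has no enolisable hydrogen), giving a group orthogonal to the benzyl ethers and stable to the next two steps.

Step 3
Reactants: 4 2,4‑bis(benzyloxy)‑6‑(methoxymethoxy)benzaldehyde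
Product: 6 2,4‑bis(benzyloxy)‑6‑(methoxymethoxy)phenol, via aryl formate 5 (not isolated)
Conditions: mCPBA, CH2Cl2, 0 °C → rt; wash (aq Na2S2O3, aq NaHCO3); then K2CO3 (cat.), MeOH, rt, under Ar
Reagents that add atoms: 3‑chloroperoxybenzoic acid, OOC(=O)c1cccc(Cl)c1
Why: Baeyer–Villiger (Dakin‑type) oxidation in which the electron‑rich trialkoxyphenyl group migrates in preference to hydrogen, and the resulting formate is removed by mild methanolysis after the peracid has been destroyed.

Step 4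
Reactants: 6 2,4‑bis(benzyloxy)‑6‑(methoxymethoxy)phenol
Product: 7 1,5‑bis(benzyloxy)‑2‑methoxy‑3‑(methoxymethoxy)benzene
Conditions: MeI, K2CO3, acetone, 50 °C, under Ar
Reagents that add atoms: iodomethane, CI
Why: Williamson methylation of the only free phenol, which fixes the future 8‑methoxy group on the central oxygen.

Step 5
Reactants: 7 1,5‑bis(benzyloxy)‑2‑methoxy‑3‑(methoxymethoxy)benzene
Product: 8 3,5‑bis(benzyloxy)‑2‑methoxyphenol
Conditions: conc. HCl (cat.), MeOH–THF, 50 °C
Reagents that add atoms: none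
Why: acid‑catalysed acetal cleavage (transacetalisation to dimethoxymethane) to which benzyl and methyl aryl ethers are inert.

Step 6
Reactants: 9 2,4,5‑trimethoxyphenylacetic acid
Product: 10 methyl 2‑(2,4,5‑trimethoxyphenyl)acetate
Conditions: MeOH, H2SO4 (cat.), reflux
Reagents that add atoms: methanol, CO
Why: Fischer esterification driven by the excess of methanol.

Step 7
Reactants: 10 methyl 2‑(2,4,5‑trimethoxyphenyl)acetate
Product: 11 methyl (Z)‑3‑hydroxy‑2‑(2,4,5‑trimethoxyphenyl)acrylate (enol form of the α‑formyl ester)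
Conditions: HCO2Me (excess), NaH, THF, 0 °C → rt; then 1 M HCl
Reagents that add atoms: methyl formate, COC=O
Why: crossed Claisen condensation (C‑formylation) of the ester enolate with the non‑enolisable formate, driven by formation of the stabilised enolate of the product, which after acidification should rest as the hydrogen‑bonded Z enol.

Step 8
Reactants: 11 methyl (Z)‑3‑hydroxy‑2‑(2,4,5‑trimethoxyphenyl)acrylate
Product: 12 methyl (Z)‑3‑(tosyloxy)‑2‑(2,4,5‑trimethoxyphenyl)acrylate
Conditions: TsCl, N‑methylimidazole, LiOH, MeCN, 0 °C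
Reagents that add atoms: 4‑toluenesulfonyl chloride, Cc1ccc(S(=O)(=O)Cl)cc1
Why: O‑sulfonylation of the lithium‑chelated enolate by the N‑sulfonylimidazolium species, which should keep the enol oxygen cis to the ester and turns C3 into an electrophilic vinylic centre.

Step 9
Reactants: 8 3,5‑bis(benzyloxy)‑2‑methoxyphenol; 12 methyl (Z)‑3‑(tosyloxy)‑2‑(2,4,5‑trimethoxyphenyl)acrylate
Product: 13 methyl (Z)‑3‑[3,5‑bis(benzyloxy)‑2‑methoxyphenoxy]‑2‑(2,4,5‑trimethoxyphenyl)acrylate
Conditions: Cs2CO3, MeCN, rt, under Ar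
Reagents that add atoms: none
Why: nucleophilic vinylic substitution (addition–elimination) of the cesium phenoxide at C3 of the β‑sulfonyloxy acrylate, expected to go with retention because tosylate leaves quickly from the ester‑stabilised carbanion.

Step 10
Reactants: 13 methyl (Z)‑3‑[3,5‑bis(benzyloxy)‑2‑methoxyphenoxy]‑2‑(2,4,5‑trimethoxyphenyl)acrylate
Product: 14 (Z)‑3‑[3,5‑bis(benzyloxy)‑2‑methoxyphenoxy]‑2‑(2,4,5‑trimethoxyphenyl)acrylic acid
Conditions: LiOH·H2O, THF–MeOH–H2O, 45 °C; then 1 M HCl to pH 3, 0 °C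
Reagents that add atoms: lithium hydroxide, [Li+].[OH-]
Why: saponification at the acyl carbon, as is routine for 3‑aryloxyacrylates, whose push–pull aryl vinyl ether resists aqueous hydroxide and brief mild acidification.

Step 11
Reactants: 14 (Z)‑3‑[3,5‑bis(benzyloxy)‑2‑methoxyphenoxy]‑2‑(2,4,5‑trimethoxyphenyl)acrylic acid
Product: 16 5,7‑bis(benzyloxy)‑8‑methoxy‑3‑(2,4,5‑trimethoxyphenyl)‑4H‑chromen‑4‑one, via mixed trifluoroacetic anhydride 15 (not isolated)
Conditions: TFAA (1.5 equiv), CH2Cl2, 0 °C → rt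
Reagents that add atoms: none
Why: TFAA turns the carboxyl group of 14 into the mixed anhydride 15, which ionises with help from the aryloxy oxygen to an acylium ion that is also a ketene–oxocarbenium ion, so C2–C3 gains single‑bond character and any E isomer can rotate into the closing Z arrangement. The acyl carbon (future C4) is then attacked by the free ortho carbon of the aryloxy ring (future C4a) and proton loss restores the arene; this is an intramolecular Friedel–Crafts acylation, the known cyclisation of 3‑aryloxyacrylic acids to chromones under anhydride or acid activation. The six‑membered pyranone ring C closes in the 6‑exo‑trig mode at the acyl carbon, with the O1–C2 bond already in place. No stereocentre is formed. Site selectivity on ring A is needed and is set by the substrate: one carbon ortho to the ether oxygen carries the methoxy group, the para carbon is out of reach of the tether, the attacking carbon is ortho to O1, ortho to the 5‑benzyloxy oxygen and para to the 7‑benzyloxy oxygen, and ring B could only close a four‑membered ring. Anhydride activation without mineral or Lewis acid is chosen so that the two benzyl ethers should survive.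

Step 12
Reactants: 16 5,7‑bis(benzyloxy)‑8‑methoxy‑3‑(2,4,5‑trimethoxyphenyl)‑4H‑chromen‑4‑one
Product: 17 5,7‑dihydroxy‑8‑methoxy‑3‑(2,4,5‑trimethoxyphenyl)‑4H‑chromen‑4‑one (isocaviunin)
Conditions: H2 (1 atm), 10% Pd/C, EtOAc–MeOH, rt
Reagents that add atoms: none
Why: hydrogenolysis of both benzyl aryl ethers in one operation, under which the vinylogous‑ester C2=C3 bond of an isoflavone is normally not reduced at 1 atm and rt.

Step 13
Reactants: 17 5,7‑dihydroxy‑8‑methoxy‑3‑(2,4,5‑trimethoxyphenyl)‑4H‑chromen‑4‑one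
Product: 18 5‑hydroxy‑8‑methoxy‑7‑[(2‑methylbut‑3‑yn‑2‑yl)oxy]‑3‑(2,4,5‑trimethoxyphenyl)‑4H‑chromen‑4‑one
Conditions: 3‑chloro‑3‑methylbut‑1‑yne, K2CO3, KI (cat.), CuI (cat.), acetone, 55 °C
Reagents that add atoms: 3‑chloro‑3‑methylbut‑1‑yne, CC(C)(Cl)C#C
Why: copper‑assisted propargylic etherification of the more acidic 7‑OH, the 5‑OH being held in a hydrogen bond to the C4 carbonyl and therefore unreactive.

Step 14
Reactants: 18 5‑hydroxy‑8‑methoxy‑7‑[(2‑methylbut‑3‑yn‑2‑yl)oxy]‑3‑(2,4,5‑trimethoxyphenyl)‑4H‑chromen‑4‑one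
Product: 19 5‑hydroxy‑8‑methoxy‑7‑[(2‑methylbut‑3‑en‑2‑yl)oxy]‑3‑(2,4,5‑trimethoxyphenyl)‑4H‑chromen‑4‑one
Conditions: H2 (1 atm), Lindlar catalyst, quinoline, EtOAc, rt
Reagents that add atoms: none
Why: Lindlar semihydrogenation of the terminal alkyne to the alkene, stopped at uptake of one equivalent so that the tertiary allyl ether is neither saturated nor hydrogenolysed.

Step 15
Reactants: 19 5‑hydroxy‑8‑methoxy‑7‑[(2‑methylbut‑3‑en‑2‑yl)oxy]‑3‑(2,4,5‑trimethoxyphenyl)‑4H‑chromen‑4‑one
Product: 21 6‑prenylisocaviunin, 5,7‑dihydroxy‑8‑methoxy‑6‑(3‑methylbut‑2‑en‑1‑yl)‑3‑(2,4,5‑trimethoxyphenyl)‑4H‑chromen‑4‑one, via C6-prenyl cyclohexadienone 20 (not isolated)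
Conditions: Eu(fod)3 (10 mol %), CHCl3, 60 °C
Reagents that add atoms: none
Why: aromatic Claisen rearrangement ([3,3] shift) of the 1,1‑dimethylallyl ether, which can end productively only at C6 because C8 carries the methoxy group and a dienone formed there cannot enolise, and the mild europium catalysis should avoid chroman formation.

## Compound list

1 | 2,4,6‑trihydroxybenzaldehyde | O=Cc1c(O)cc(O)cc1O | starting material
2 | 4‑(benzyloxy)‑2,6‑dihydroxybenzaldehyde | O=Cc1c(O)cc(OCc2ccccc2)cc1O | intermediate (not isolated)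
3 | 2,4‑bis(benzyloxy)‑6‑hydroxybenzaldehyde | O=Cc1c(O)cc(OCc2ccccc2)cc1OCc1ccccc1 | intermediate
4 | 2,4‑bis(benzyloxy)‑6‑(methoxymethoxy)benzaldehyde | COCOc1cc(OCc2ccccc2)cc(OCc2ccccc2)c1C=O | intermediate
5 | 2,4‑bis(benzyloxy)‑6‑(methoxymethoxy)phenyl formate | COCOc1cc(OCc2ccccc2)cc(OCc2ccccc2)c1OC=O | intermediate (not isolated)
6 | 2,4‑bis(benzyloxy)‑6‑(methoxymethoxy)phenol | COCOc1cc(OCc2ccccc2)cc(OCc2ccccc2)c1O | intermediate
7 | 1,5‑bis(benzyloxy)‑2‑methoxy‑3‑(methoxymethoxy)benzene | COCOc1cc(OCc2ccccc2)cc(OCc2ccccc2)c1OC | intermediate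
8 | 3,5‑bis(benzyloxy)‑2‑methoxyphenol | COc1c(O)cc(OCc2ccccc2)cc1OCc1ccccc1 | intermediate
9 | 2,4,5‑trimethoxyphenylacetic acid | COc1cc(OC)c(CC(=O)O)cc1OC | starting material
10 | methyl 2‑(2,4,5‑trimethoxyphenyl)acetate | COC(=O)Cc1cc(OC)c(OC)cc1OC | intermediate
11 | methyl (Z)‑3‑hydroxy‑2‑(2,4,5‑trimethoxyphenyl)acrylate | COC(=O)/C(c1cc(OC)c(OC)cc1OC)=C\O | intermediate
12 | methyl (Z)‑3‑(tosyloxy)‑2‑(2,4,5‑trimethoxyphenyl)acrylate | COC(=O)/C(c1cc(OC)c(OC)cc1OC)=C\OS(=O)(=O)c1ccc(C)cc1 | intermediate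
13 | methyl (Z)‑3‑[3,5‑bis(benzyloxy)‑2‑methoxyphenoxy]‑2‑(2,4,5‑trimethoxyphenyl)acrylate | COC(=O)/C(c1cc(OC)c(OC)cc1OC)=C\Oc1cc(OCc2ccccc2)cc(OCc2ccccc2)c1OC | intermediate
14 | (Z)‑3‑[3,5‑bis(benzyloxy)‑2‑methoxyphenoxy]‑2‑(2,4,5‑trimethoxyphenyl)acrylic acid | OC(=O)/C(c1cc(OC)c(OC)cc1OC)=C\Oc1cc(OCc2ccccc2)cc(OCc2ccccc2)c1OC | intermediate (key‑step precursor)
15 | (Z)‑3‑[3,5‑bis(benzyloxy)‑2‑methoxyphenoxy]‑2‑(2,4,5‑trimethoxyphenyl)acrylic trifluoroacetic anhydride | O=C(OC(=O)C(F)(F)F)/C(c1cc(OC)c(OC)cc1OC)=C\Oc1cc(OCc2ccccc2)cc(OCc2ccccc2)c1OC | intermediate (not isolated)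
16 | 5,7‑bis(benzyloxy)‑8‑methoxy‑3‑(2,4,5‑trimethoxyphenyl)‑4H‑chromen‑4‑one | O=c1c(-c2cc(OC)c(OC)cc2OC)coc2c(OC)c(OCc3ccccc3)cc(OCc3ccccc3)c12 | intermediate (key‑step product)
17 | 5,7‑dihydroxy‑8‑methoxy‑3‑(2,4,5‑trimethoxyphenyl)‑4H‑chromen‑4‑one (isocaviunin) | O=c1c(-c2cc(OC)c(OC)cc2OC)coc2c(OC)c(O)cc(O)c12 | intermediate
18 | 5‑hydroxy‑8‑methoxy‑7‑[(2‑methylbut‑3‑yn‑2‑yl)oxy]‑3‑(2,4,5‑trimethoxyphenyl)‑4H‑chromen‑4‑one | O=c1c(-c2cc(OC)c(OC)cc2OC)coc2c(OC)c(OC(C)(C)C#C)cc(O)c12 | intermediate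
19 | 5‑hydroxy‑8‑methoxy‑7‑[(2‑methylbut‑3‑en‑2‑yl)oxy]‑3‑(2,4,5‑trimethoxyphenyl)‑4H‑chromen‑4‑one | O=c1c(-c2cc(OC)c(OC)cc2OC)coc2c(OC)c(OC(C)(C)C=C)cc(O)c12 | intermediate
20 | 5‑hydroxy‑8‑methoxy‑6‑(3‑methylbut‑2‑en‑1‑yl)‑3‑(2,4,5‑trimethoxyphenyl)‑6H‑chromene‑4,7‑dione (racemic, transient) | O=C1C(-c2cc(OC)c(OC)cc2OC)=COC2=C(OC)C(=O)C(CC=C(C)C)C(O)=C12 | intermediate (not isolated)
21 | 6‑prenylisocaviunin | COc1cc(OC)c(-c2coc3c(OC)c(O)c(CC=C(C)C)c(O)c3c2=O)cc1OC | target

## Step count

Total: 15 steps. Longest linear sequence: 12 steps (steps 1–5 and 9–15, from 1). The second branch (steps 6–8, from 9) joins at step 9.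

## Steps most likely to fail

Step 11 (ring closure). The acyl group of a push–pull acid may be too weakly electrophilic under anhydride activation alone. Stronger acid would then be needed, which risks cleavage or migration of the benzyl ethers and scission of the aryl vinyl ether before the ring closes. Fallback with known chemistry, closing the same C4–C4a bond at the dihydro level: it sets out from 8 and 10 and comes back at 16. Ester 10 is methylenated (paraformaldehyde, K2CO3, Bu4NI, toluene, 80 °C) to methyl 2‑(2,4,5‑trimethoxyphenyl)acrylate F1. Oxa‑Michael addition of phenol 8 (DBU cat., MeCN) should give racemic methyl 3‑[3,5‑bis(benzyloxy)‑2‑methoxyphenoxy]‑2‑(2,4,5‑trimethoxyphenyl)propanoate F2. Neutral ester cleavage (Me3SnOH, 1,2‑dichloroethane, 80 °C), chosen to avoid retro‑Michael loss of the phenoxide, gives racemic 3‑[3,5‑bis(benzyloxy)‑2‑methoxyphenoxy]‑2‑(2,4,5‑trimethoxyphenyl)propanoic acid F3. Its acyl group has no donor conjugation and no alkene geometry, so TFAA in CH2Cl2 at 0 °C should close racemic 5,7‑bis(benzyloxy)‑8‑methoxy‑3‑(2,4,5‑trimethoxyphenyl)chroman‑4‑one F4. Dehydrogenation of C2–C3 with DDQ in dioxane at reflux then gives 16.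

Step 15 (Claisen shift). The tertiary allyl ether may ionise instead of rearranging, with loss of isoprene back to 17 or a 1,3‑shift to the 7‑O‑prenyl ether. The new prenyl group may also cyclise onto O5 or O7 to chromans. Fallback by cross‑coupling: it sets out from 17 and comes back at 21. Iodination with NIS (1 equiv, DMF, 0 °C) at C6, the only free carbon of the phenolic ring A, should give 5,7‑dihydroxy‑6‑iodo‑8‑methoxy‑3‑(2,4,5‑trimethoxyphenyl)‑4H‑chromen‑4‑one F5. Stille coupling with tributyl(3‑methylbut‑2‑en‑1‑yl)stannane (Pd(PPh3)4, DMF, 90 °C) then installs the linear prenyl group and gives 21.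

Step 13 (tertiary propargyl ether). Etherification at O7, which is crowded by the 8‑methoxy group, may be slow, and elimination of the tertiary chloride to the enyne or C‑alkylation at C6 may take over. Fallback by Tsuji–Trost O‑allylation: it sets out from 17 and comes back at 19, so that 18 and step 14 are bypassed. tert‑Butyl (2‑methylbut‑3‑en‑2‑yl) carbonate F6 is prepared from 2‑methylbut‑3‑en‑2‑ol (n‑BuLi, Boc2O, THF). With Pd(PPh3)4 (cat.) in THF at 0 °C it should transfer the 1,1‑dimethylallyl group to the 7‑OH through attack of the phenoxide at the more substituted end of the π‑allyl complex, giving 19.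

## Further compounds

F1 | step 11 | methyl 2‑(2,4,5‑trimethoxyphenyl)acrylate | COC(=O)C(=C)c1cc(OC)c(OC)cc1OC
F2 | step 11 | methyl 3‑[3,5‑bis(benzyloxy)‑2‑methoxyphenoxy]‑2‑(2,4,5‑trimethoxyphenyl)propanoate (racemic) | COC(=O)C(COc1cc(OCc2ccccc2)cc(OCc2ccccc2)c1OC)c1cc(OC)c(OC)cc1OC
F3 | step 11 | 3‑[3,5‑bis(benzyloxy)‑2‑methoxyphenoxy]‑2‑(2,4,5‑trimethoxyphenyl)propanoic acid (racemic) | OC(=O)C(COc1cc(OCc2ccccc2)cc(OCc2ccccc2)c1OC)c1cc(OC)c(OC)cc1OC
F4 | step 11 | 5,7‑bis(benzyloxy)‑8‑methoxy‑3‑(2,4,5‑trimethoxyphenyl)chroman‑4‑one (racemic) | O=C1C(c2cc(OC)c(OC)cc2OC)COc2c(OC)c(OCc3ccccc3)cc(OCc3ccccc3)c12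
F5 | step 15 | 5,7‑dihydroxy‑6‑iodo‑8‑methoxy‑3‑(2,4,5‑trimethoxyphenyl)‑4H‑chromen‑4‑one | COc1cc(OC)c(-c2coc3c(OC)c(O)c(I)c(O)c3c2=O)cc1OC
F6 | step 13 | tert‑butyl (2‑methylbut‑3‑en‑2‑yl) carbonate | CC(C)(C)OC(=O)OC(C)(C)C=C
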